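(All runs were computed with made-up constants, noise included.)

E, the ring, is what this flask is run for, and I start from a rule of thumb of the bench for closing rings under dilution.

| flask | G | remark | time |
|---|---|---|---|
| alpha | 0.025 M | run made earlier |  |
| epsilon | 0.10 M | run made earlier |  |
| flask | 0.050 M |  | 2.0 min |

| run | time / s | G / % | E / % |
|---|---|---|---|
| alpha | 20.0 | 12.8 | 75.9 |
| alpha | 40.0 | 0.2 | 90.0 |
| alpha | 60.0 | 0.2 | 88.7 |
| alpha | 80.0 | 0.2 | 89.2 |
| alpha | 90.0 | 1.2 | 89.4 |
| alpha | 120 | 0.9 | 86.8 |
| epsilon | 10.0 | 21.4 | 35.6 |
| epsilon | 25.0 | 9.4 | 55.6 |
| epsilon | 40.0 | 2.3 | 63.3 |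
| epsilon | 60.0 | 0 | 65.3 |
| epsilon | 90.0 | 0 | 65.2 |
| epsilon | 120 | 0 | 67.0 |

(each reading ± 1 percentage point)

- the reaction counts as stopped when no species that holds the G changes by six tenths of a point or more over the second half of the time

* which holds at 2.0 min: what has brought the reaction to rest, or that it has not come to rest (forward and back rates have come level / all of G has reacted / it is still moving)
* part of the G gone at 2.0 min
* the E standing at 2.0 min, as a percentage of the G charged

In the alpha and epsilon runs E stays level while G reads 0.9% and 0% at 120 s, so I expect this flask to come to rest when G is used up. The question is then how much E stands, and the plateau readings average 88.8% in alpha and 65.8% in epsilon. The bench rule makes the share lost grow in step with the charge, and from alpha it gives this flask a loss of 22.4%, but between the two runs the rule already stops working, since the charge rises by a factor of 4.00 and the loss by 3.05. So I divide the rate of loss by the rate of ring closure, which removes time, and if closure takes one molecule and the loss two, the quotient follows concentration. I assume that over a whole run the G lost per G ringed, divided by the charge, stays constant as a selectivity factor; it reads 5.03 M⁻¹ in alpha and 5.19 M⁻¹ in epsilon, and I carry the mean of these readings, 5.11 M⁻¹, as the factor b. For this flask, with c(G) charged at 0.050 M, I reckon E as one over one plus b times that charge, which is 79.6%.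

The forecast says for 2.0 min: all of G has reacted, with 100% of G gone and E at 79.5%, between 76% and 83%, on the ground that “That points to first-order ring closure competing with a second-order side reaction.” Its formula differs from mine, but both rest on the same two plateaus, so their closeness checks nothing.

The flask gives 79.2% of E, with >99.9% of G gone: all of G has reacted.

    G + E → D (k = 0.698 M⁻¹ s⁻¹)
    2 G → X (k = 0.00146 M⁻¹ s⁻¹)
    2 G ⇌ Z (K = 21.0 M⁻¹, k = 4.73 M⁻¹ s⁻¹)
    G → E (k = 0.124 s⁻¹)

At 2.00 min this flask holds D at 20.8% of the G charged, each D counted as two G, with G at 0%. Its own E gives b as 5.25 M⁻¹, beside the 5.11 M⁻¹ carried from the runs. For the neighbour flask with 0.030 M of G, the carried b gives 86.7%, and that flask holds 86.1% of E.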